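If this substrate falls by acid catalysis while a feed thins the flask, its fall can be counted on a clock in powers of ten.

substrate 0.010 M; acid 0.300 mM; scavenger 1.00 equiv (fed, over 80 s); time 2.5 min; the fed solution adds 1.0 times the starting volume

- part of the substrate that has reacted at 2.5 min
- pH of the solution at 2.5 min

- acid is the free proton; pH is minus the decimal logarithm of its molar concentration
- in percentages every species weighs as the substrate in it: one idle adduct A counts as two
- for target the idle adduct A is counted in
- for weak acid the idle adduct B is counted in
- charges are per starting volume, the dose included; the dosed solution carries all of it
- in an amount of target, one idle adduct A counts as one target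
- what has gone from substrate into another species counts as reacted, even if it can come back
- run time (flask): 2.5 min

    weak acid + target → side product (k1 = 3.1 /M/s)
    weak acid + scavenger → scavenged by-product (k2 = 170 /M/s)
    substrate → weak acid + target (k3 = 1.1 × 10⁻⁴ /s)
    substrate + acid → weak acid + acid + target (k4 = 130 /M/s)
    weak acid ⇌ conjugate base + acid, settled at all times (K5 = 1.6 × 10⁻⁹ M)
    substrate + target ⇌ idle adduct A, settled at all times (K6 = 440 /M)
    substrate + weak acid ⇌ idle adduct B, settled at all times (K7 = 270 /M)

Substrate plus acid gives target and weak acid, and the acid comes back. That step has constant 130 /M/s and, as charged, a substrate half-life of 0.30 min, much shorter than the 110 min of the uncatalysed step, so I reckon with it as a pseudo-first-order fall.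

The feed doubles the volume, taking the acid to 0.150 mM. Summing k4 times the acid concentration over time gives 2.16 natural-log units during the feed and 1.36 after it, together E = 3.53. Turned into powers of ten, this is the acid clock D = 1.53, the decades of fall the acid offers an unhindered substrate, which leaves 2.93%.

The weak link is that substrate binds target as idle adduct A, and bound substrate doesn't react. K6 times the starting substrate is 4.4, and after dilution b = 2.20. Let S be the share of the charge not yet turned over, free plus bound. Its free part is S over one plus b times the target share, taken as the rest of the charge. Integrating, with a term in S dropped, gives the decades of S: D plus b in powers of ten, over one plus b. That is 0.777, so S is 16.7%, of which 5.89% is free. I commit to 94.1% reacted, with the bound part counted as reacted.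

The forecast gives 93.7%, slightly lower than mine, and pH 3.82, which is the pH of my 0.150 mM. It holds that “binding to target holds back part of it”.

The flask gives 93.3% and pH 3.82.

In this flask at 2.50 min, free substrate plus the substrate inside idle adduct A comes to 16.8%, against my S of 16.7%. The neighbour flask holds 7.5 × 10⁻⁴ M of acid, all other charges as here, so its clock reads 3.83. The same rule gives S = 3.20% and free substrate 1.02%. That flask ends with free plus bound substrate at 3.21%, free substrate at 1.1%, and 98.9% reacted.

The numbers of this flask are invented.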